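**Retrosynthetic overview**

- The target comes from its MOM ether by mild acid methanolysis. The dioxane is the only ring formed and is closed last, by making O1–C8a through a Pd-catalysed intramolecular O-arylation of a (1R,2R)-1-aryl-2-(2-bromoaryloxy)propan-1-ol, retentive at both stereocentres. Both benzene rings are bought.
- The (1R,2R) alcohol comes from the racemic 2-aryloxy-1-arylpropan-1-one by asymmetric hydrogenation with dynamic kinetic resolution, which makes the C2–H bond and fixes C2 and C3 together.
- Feature used: in the dioxane numbering O1–C2(syringyl)–C3(CH3)–O4 (ring A: C4a on O4, C5 OMe, C7 propenyl, C8a on O1), a ketone at C2 makes the C3–H acidic, helped by the geminal O4 aryloxy group. C3 can therefore stay racemic and is funnelled when C2 is reduced.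
- The racemic ketone comes from Takai ethylidenation of an aldehyde (the C7 propenyl group), after SN2 ether formation (C3–O4) between 5-bromovanillin and the α-bromopropiophenone made from MOM-protected syringaldehyde (EtMgBr, oxidation, bromination).

Key step: step 7

Assumption: the facial sense of RuCl2[(R)-xylbinap][(R)-daipen] on the precursor ketone is taken to be the one known for simple aryl alkyl ketones. If it proves opposite, the (S),(S) catalyst is used and nothing else changes.

**Route**

Step 1
Reactants: 1 syringaldehyde (4-hydroxy-3,5-dimethoxybenzaldehyde)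
Product: 2 3,5-dimethoxy-4-(methoxymethoxy)benzaldehyde
Conditions: MOMCl, iPr2NEt, CH2Cl2, 0 °C → rt
Reagents that add atoms: chloromethyl methyl ether (MOMCl), COCCl
Why: O-alkylation of the acidic phenol (MOM protection) gives an acetal that withstands the Grignard, enolate, organochromium, alkoxide and carbonate conditions that follow.

Step 2
Reactants: 2 3,5-dimethoxy-4-(methoxymethoxy)benzaldehyde
Product: 3 rac-1-[3,5-dimethoxy-4-(methoxymethoxy)phenyl]propan-1-ol
Conditions: EtMgBr, THF, 0 °C; aq. NH4Cl
Reagents that add atoms: ethylmagnesium bromide, CC[Mg]Br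
Why: Grignard addition to the aryl aldehyde installs the C3 and methyl carbons; the racemic carbinol centre is removed in the next step.

Step 3
Reactants: 3 rac-1-[3,5-dimethoxy-4-(methoxymethoxy)phenyl]propan-1-ol
Product: 4 1-[3,5-dimethoxy-4-(methoxymethoxy)phenyl]propan-1-one
Conditions: Dess–Martin periodinane, CH2Cl2, rt
Reagents that add atoms: none
Why: Dess–Martin oxidation of a benzylic secondary alcohol proceeds under near-neutral conditions that leave the MOM acetal and the electron-rich ring alone.

Step 4
Reactants: 4 1-[3,5-dimethoxy-4-(methoxymethoxy)phenyl]propan-1-one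
Product: 6 rac-2-bromo-1-[3,5-dimethoxy-4-(methoxymethoxy)phenyl]propan-1-one, via trimethylsilyl enol ether 5 (not isolated)
Conditions: LiN(SiMe3)2, TMSCl, THF, −78 → 0 °C; then NBS, THF, 0 °C
Reagents that add atoms: N-bromosuccinimide, O=C1CCC(=O)N1Br; chlorotrimethylsilane, C[Si](C)(C)Cl (its atoms stay only in intermediate 5)
Why: Kinetic enolisation and O-silylation followed by electrophilic bromination of the silyl enol ether with NBS gives the α-bromoketone without releasing HBr, which would cleave the MOM group; the new centre is racemic.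

Step 5
Reactants: 6 rac-2-bromo-1-[3,5-dimethoxy-4-(methoxymethoxy)phenyl]propan-1-one; 7 5-bromovanillin (3-bromo-4-hydroxy-5-methoxybenzaldehyde)
Product: 8 rac-3-bromo-4-[1-[3,5-dimethoxy-4-(methoxymethoxy)phenyl]-1-oxopropan-2-yl]oxy-5-methoxybenzaldehyde
Conditions: K2CO3, DMF, rt
Reagents that add atoms: none
Why: Williamson ether synthesis, in which the phenoxide of 7 displaces the carbonyl-activated secondary bromide by SN2 to form the C3–O4 bond; the centre is racemic and is corrected in step 7.

Step 6
Reactants: 8 rac-3-bromo-4-[1-[3,5-dimethoxy-4-(methoxymethoxy)phenyl]-1-oxopropan-2-yl]oxy-5-methoxybenzaldehyde; 9 1,1-diiodoethane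
Product: 10 rac-2-[2-bromo-6-methoxy-4-[(E)-prop-1-enyl]phenoxy]-1-[3,5-dimethoxy-4-(methoxymethoxy)phenyl]propan-1-one
Conditions: CrCl2 (8 equiv), 9 (2 equiv), THF, 0 °C → rt
Reagents that add atoms: none
Why: Takai–Utimoto alkylidenation, in which the non-basic geminal dichromium reagent from 9 and divalent chromium adds to the aldehyde but not to the ketone and eliminates to the (E)-alkene, leaving the enolisable α-aryloxy ketone and the aryl bromide intact.

Step 7
Reactants: 10 rac-2-[2-bromo-6-methoxy-4-[(E)-prop-1-enyl]phenoxy]-1-[3,5-dimethoxy-4-(methoxymethoxy)phenyl]propan-1-one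
Product: 11 (1R,2R)-2-[2-bromo-6-methoxy-4-[(E)-prop-1-enyl]phenoxy]-1-[3,5-dimethoxy-4-(methoxymethoxy)phenyl]propan-1-ol
Conditions: RuCl2[(R)-xylbinap][(R)-daipen] (1 mol%), KOtBu (20 mol%), H2 (10 atm), iPrOH/toluene, 25 °C
Reagents that add atoms: none
Why: KOtBu turns the dichloride into the ruthenium hydride carrying the daipen NH2 group, which passes hydride from ruthenium and a proton from nitrogen to the C=O of 10 through an outer-sphere six-membered transition state, while the same base racemises the CH(CH3)(OAr) carbon through the potassium enolate faster than the slower ketone enantiomer is reduced. The closest known reaction type is the Noyori asymmetric hydrogenation of racemic α-heteroatom-substituted aryl ketones with dynamic kinetic resolution. No ring closes and no skeletal bond forms; only the C1–H bond is made. The carbinol centre (C1, later C2 of the dioxane) is set by the catalyst, whose (R),(R) ligand pair is expected to deliver hydride to the face that gives the (S)-1-arylethanol arrangement from simple aryl alkyl ketones, which reads 1R here because the CH(OAr) carbon outranks the aryl carbon. The methyl-bearing centre (C2, later C3) is set by the polar Felkin–Anh preference, with the aryloxy group anti to the incoming hydride, which makes the (R)-ketone the fast-reacting enantiomer and leads to the syn (threo) alcohol. The step needs C=O reduction without touching the propenyl C=C or the C–Br bond and needs racemisation to outrun reduction; the first is secured by the outer-sphere mechanism, which offers the alkene and the bromide no site at the metal, and the second by the aryl ketone and aryloxy groups that acidify the C2–H, whose enolate cannot eliminate because the aryloxy group sits on the enolate carbon itself.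

Step 8
Reactants: 11 (1R,2R)-2-[2-bromo-6-methoxy-4-[(E)-prop-1-enyl]phenoxy]-1-[3,5-dimethoxy-4-(methoxymethoxy)phenyl]propan-1-ol
Product: 12 (2R,3R)-2-[3,5-dimethoxy-4-(methoxymethoxy)phenyl]-5-methoxy-3-methyl-7-[(E)-prop-1-enyl]-2,3-dihydro-1,4-benzodioxine
Conditions: Pd(OAc)2 (5 mol%), 2-(di-tert-butylphosphino)-1,1'-binaphthyl (6 mol%), Cs2CO3, toluene, 80 °C
Reagents that add atoms: none
Why: Buchwald–Hartwig intramolecular C–O coupling (oxidative addition of zerovalent palladium into C–Br, alkoxide binding, then C–O reductive elimination, which the bulky phosphine favours over β-hydride elimination) closes the six-membered dioxane at O1–C8a; neither C–O bond at a stereocentre is broken, so (1R,2R) becomes trans-(2R,3R).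

Step 9
Reactants: 12 (2R,3R)-2-[3,5-dimethoxy-4-(methoxymethoxy)phenyl]-5-methoxy-3-methyl-7-[(E)-prop-1-enyl]-2,3-dihydro-1,4-benzodioxine
Product: 13 4-[(2R,3R)-5-methoxy-3-methyl-7-[(E)-prop-1-enyl]-2,3-dihydro-1,4-benzodioxin-2-yl]-2,6-dimethoxyphenol (CNP0227775.1)
Conditions: HCl (aq., 3 equiv), MeOH/THF, rt
Reagents that add atoms: none
Why: Acid-catalysed acetal solvolysis removes the aryl MOM ether under dilute acid at room temperature, conditions under which the propenyl group should not add methanol or dimerise; any reversible ionisation at the benzylic C2 would return to the more stable trans isomer, so both stereocentres should be kept.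

**Compound list**

1 | syringaldehyde (4-hydroxy-3,5-dimethoxybenzaldehyde) | COc1cc(C=O)cc(OC)c1O | starting material
2 | 3,5-dimethoxy-4-(methoxymethoxy)benzaldehyde | COCOc1c(OC)cc(C=O)cc1OC | intermediate
3 | rac-1-[3,5-dimethoxy-4-(methoxymethoxy)phenyl]propan-1-ol | CCC(O)c1cc(OC)c(OCOC)c(OC)c1 | intermediate
4 | 1-[3,5-dimethoxy-4-(methoxymethoxy)phenyl]propan-1-one | CCC(=O)c1cc(OC)c(OCOC)c(OC)c1 | intermediate
5 | [(Z)-1-[3,5-dimethoxy-4-(methoxymethoxy)phenyl]prop-1-enyl]oxy-trimethylsilane (trimethylsilyl enol ether, not isolated) | C/C=C(\O[Si](C)(C)C)c1cc(OC)c(OCOC)c(OC)c1 | intermediate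
6 | rac-2-bromo-1-[3,5-dimethoxy-4-(methoxymethoxy)phenyl]propan-1-one | CC(Br)C(=O)c1cc(OC)c(OCOC)c(OC)c1 | intermediate
7 | 5-bromovanillin (3-bromo-4-hydroxy-5-methoxybenzaldehyde) | O=Cc1cc(Br)c(O)c(OC)c1 | starting material
8 | rac-3-bromo-4-[1-[3,5-dimethoxy-4-(methoxymethoxy)phenyl]-1-oxopropan-2-yl]oxy-5-methoxybenzaldehyde | O=Cc1cc(OC)c(OC(C)C(=O)c2cc(OC)c(OCOC)c(OC)c2)c(Br)c1 | intermediate
9 | 1,1-diiodoethane | CC(I)I | starting material
10 | rac-2-[2-bromo-6-methoxy-4-[(E)-prop-1-enyl]phenoxy]-1-[3,5-dimethoxy-4-(methoxymethoxy)phenyl]propan-1-one | C/C=C/c1cc(OC)c(OC(C)C(=O)c2cc(OC)c(OCOC)c(OC)c2)c(Br)c1 | intermediate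
11 | (1R,2R)-2-[2-bromo-6-methoxy-4-[(E)-prop-1-enyl]phenoxy]-1-[3,5-dimethoxy-4-(methoxymethoxy)phenyl]propan-1-ol | C/C=C/c1cc(OC)c(O[C@H](C)[C@H](O)c2cc(OC)c(OCOC)c(OC)c2)c(Br)c1 | intermediate
12 | (2R,3R)-2-[3,5-dimethoxy-4-(methoxymethoxy)phenyl]-5-methoxy-3-methyl-7-[(E)-prop-1-enyl]-2,3-dihydro-1,4-benzodioxine | C/C=C/c1cc(OC)c2c(c1)O[C@H](c1cc(OC)c(OCOC)c(OC)c1)[C@@H](C)O2 | intermediate
13 | 4-[(2R,3R)-5-methoxy-3-methyl-7-[(E)-prop-1-enyl]-2,3-dihydro-1,4-benzodioxin-2-yl]-2,6-dimethoxyphenol | C/C=C/c1cc(OC)c2c(c1)O[C@H](c1cc(OC)c(O)c(OC)c1)[C@@H](C)O2 | target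

**Step count**

Total steps: 9. Longest linear sequence: 9 steps (1 to 13 through steps 1–9); 7 enters at step 5 and 9 at step 6.

**Steps most likely to fail, with fallbacks**

Step 7. Enolate racemisation may be slower than hydrogenation, or the Felkin bias may be weak, so that syn and anti alcohols form together or the syn alcohol has low enantiomeric purity. The fallback replaces catalyst control by substrate-controlled reduction and classical resolution. Setting out from ketone 10, LiBH(s-Bu)3 in THF at −78 °C should give, by Felkin-controlled hydride delivery, the racemic syn alcohol rac-(1R*,2R*)-2-[2-bromo-6-methoxy-4-[(E)-prop-1-enyl]phenoxy]-1-[3,5-dimethoxy-4-(methoxymethoxy)phenyl]propan-1-ol F1. Esterification with (S)-2-methoxy-2-phenylacetic acid (DCC, DMAP, CH2Cl2) and chromatographic separation of the two diastereomeric esters should give (1R,2R)-2-[2-bromo-6-methoxy-4-[(E)-prop-1-enyl]phenoxy]-1-[3,5-dimethoxy-4-(methoxymethoxy)phenyl]propyl (2S)-2-methoxy-2-phenylacetate F2. Methanolysis (K2CO3, MeOH, rt) comes back to the route at alcohol 11.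

Step 8. β-Hydride elimination from the palladium alkoxide may outrun C–O reductive elimination, oxidising the carbinol and removing the bromine, or the arylpalladium species may be diverted by the propenyl group. The fallback replaces the bromide by a phenol and closes the ring under thermodynamic control. Setting out from alcohol 11, Miyaura borylation (B2pin2, PdCl2(dppf), KOAc, dioxane, 80 °C; acetate does not form the alkoxide) should give (1R,2R)-1-[3,5-dimethoxy-4-(methoxymethoxy)phenyl]-2-[2-methoxy-4-[(E)-prop-1-enyl]-6-(4,4,5,5-tetramethyl-1,3,2-dioxaborolan-2-yl)phenoxy]propan-1-ol F3. Oxidation with NaBO3·4H2O in THF/H2O at rt should give 2-[(1R,2R)-1-[3,5-dimethoxy-4-(methoxymethoxy)phenyl]-1-hydroxypropan-2-yl]oxy-3-methoxy-5-[(E)-prop-1-enyl]phenol F4. TsOH·H2O in wet THF at 40 °C should then remove the MOM group and ionise the 4-hydroxybenzylic alcohol to the quinone methide, which the neighbouring phenol captures reversibly to give the more stable trans dioxane with C3 untouched. The fallback thus comes back to the route at target 13.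

Step 6. The organochromium reagent may add with incomplete E-selectivity, or divalent chromium may attack the α-aryloxy ketone (addition to its C=O or reductive loss of the aryloxy group). The fallback makes the alkene before the ether. Setting out from 5-bromovanillin 7, Wittig reaction with the ylide from ethyltriphenylphosphonium bromide (KOtBu 2.2 equiv, THF, 0 °C → rt) should give the E/Z mixture of 2-bromo-6-methoxy-4-(prop-1-enyl)phenol F5. Catalytic PdCl2(MeCN)2 in CH2Cl2 should equilibrate it to 2-bromo-6-methoxy-4-[(E)-prop-1-enyl]phenol F6. O-Alkylation of this phenol with bromoketone 6 (K2CO3, DMF, rt) comes back to the route at ketone 10, bypassing 8.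

Further compounds
F1 | step 7 | rac-(1R*,2R*)-2-[2-bromo-6-methoxy-4-[(E)-prop-1-enyl]phenoxy]-1-[3,5-dimethoxy-4-(methoxymethoxy)phenyl]propan-1-ol (racemate, relative configuration drawn) | C/C=C/c1cc(OC)c(O[C@H](C)[C@H](O)c2cc(OC)c(OCOC)c(OC)c2)c(Br)c1
F2 | step 7 | (1R,2R)-2-[2-bromo-6-methoxy-4-[(E)-prop-1-enyl]phenoxy]-1-[3,5-dimethoxy-4-(methoxymethoxy)phenyl]propyl (2S)-2-methoxy-2-phenylacetate | C/C=C/c1cc(OC)c(O[C@H](C)[C@H](OC(=O)[C@@H](OC)c3ccccc3)c2cc(OC)c(OCOC)c(OC)c2)c(Br)c1
F3 | step 8 | (1R,2R)-1-[3,5-dimethoxy-4-(methoxymethoxy)phenyl]-2-[2-methoxy-4-[(E)-prop-1-enyl]-6-(4,4,5,5-tetramethyl-1,3,2-dioxaborolan-2-yl)phenoxy]propan-1-ol | C/C=C/c1cc(OC)c(O[C@H](C)[C@H](O)c2cc(OC)c(OCOC)c(OC)c2)c(B3OC(C)(C)C(C)(C)O3)c1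
F4 | step 8 | 2-[(1R,2R)-1-[3,5-dimethoxy-4-(methoxymethoxy)phenyl]-1-hydroxypropan-2-yl]oxy-3-methoxy-5-[(E)-prop-1-enyl]phenol | C/C=C/c1cc(OC)c(O[C@H](C)[C@H](O)c2cc(OC)c(OCOC)c(OC)c2)c(O)c1
F5 | step 6 | 2-bromo-6-methoxy-4-(prop-1-enyl)phenol (E/Z mixture) | CC=Cc1cc(Br)c(O)c(OC)c1
F6 | step 6 | 2-bromo-6-methoxy-4-[(E)-prop-1-enyl]phenol | C/C=C/c1cc(Br)c(O)c(OC)c1
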